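All runs are simulated on assumed constants; noise was put on by code.

The easy step is to follow D, of which cedar, ash, alder and larch each get 20.0 mM: in Tuesday's and Saturday's readings the last two values of J lie within the scatter of each other, which we take as a sign that D's part is over, while Monday's readings show no clear shape.

common to all: X 20 mM
- Monday's: D 20 mM; G 50 µM; temperature 20 °C; run made earlier
- Tuesday's: D 20 mM; G 200 µM; temperature 45 °C; run made earlier
- Saturday's: D 30 mM; G 100 µM; temperature 20 °C; run made earlier
- cedar: D 20.0 mM; G 100 µM; at 25 °C until 30 min, from then on at 65 °C; time 40 min
- ash: D 20.0 mM; G 100 µM; temperature 25 °C; time 40 min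
- alder: D 20.0 mM; G 100 µM; temperature 45 °C; time 40 min
- larch: D 20.0 mM; G 100 µM; temperature 65 °C; time 40 min

| run | time / min | J / % |
|---|---|---|
| Monday's | 10.0 | 3 |
| Monday's | 20.0 | 2 |
| Monday's | 30.0 | 1 |
| Monday's | 40.0 | 5 |
| Tuesday's | 2.00 | 19 |
| Tuesday's | 6.00 | 20 |
| Tuesday's | 10.0 | 21 |
| Tuesday's | 15.0 | 21 |
| Saturday's | 3.00 | 0 |
| Saturday's | 8.00 | 1 |
| Saturday's | 15.0 | 3 |
| Saturday's | 40.0 | 3 |

(standard deviation of a reading: 1.5 percentage points)

- solid, in amounts per volume of the solution: X
- at the start none of X is in solution
- in a conversion D counts as not yet reacted
- what has only dissolved of X counts as not reacted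

- the best flask by amount of J, in percent of the X and D together charged; "all alike" if 1.5 percentage points covers them all (cedar / ash / alder / larch / all alike)
- amount of J at the end, in percent of the X and D together charged, cedar
- amount of J at the end, in percent of the X and D together charged, ash
- amount of J at the end, in percent of the X and D together charged, alder
- amount of J at the end, in percent of the X and D together charged, larch

Saturday's run has the same 100 µM of G as our flasks but is colder, and its readings stand level from 15.0 min on, within the scatter. So we name the levelling time τ, 15.0 min: the time from which the readings of J show no further rise beyond the scatter, as read there, and which we take as the time D's part lasts. Two times then matter, τ and the time a flask stays at its first temperature. The last readings differ as well: Tuesday's 21% at 45 °C stands above Saturday's 3% at 20 °C, though these two runs also differ in G and D. We read this as kinetic rather than thermodynamic control: a yield from D made at the temperature D lasted at, not a balance that follows later heating. Cedar, at 25 °C, is warmer than Saturday's run, and Saturday's τ is about half of the 30 min before cedar's heating, so our own reckoning puts cedar level with ash, near Monday's last 5%.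

The forecast gives cedar 36%, ash 4%, alder 20% and larch 37%, with larch best, and says: “Cedar's ten hot minutes should suffice, so cedar is about equal to larch, unless G dies when hot.” On cedar we part from it.

    E ⇌ D (K = 1.31, k = 0.0287 min⁻¹, Ea = 96.0 kJ mol⁻¹, ΔH = −90.0 kJ mol⁻¹)
    E + G → G + J (k = 3100 L mol⁻¹ min⁻¹, Ea = 35.0 kJ mol⁻¹)
    G + D → G + Q (k = 5220 L mol⁻¹ min⁻¹, Ea = 43.0 kJ mol⁻¹)
    X ⇌ E, rate k4*(cs4 - [E]) while solid is left; crystals form when [E] > cs4 (solubility = 1.00 mM, k = 0.0720 min⁻¹)
    (constants at 25 °C)

The flasks give cedar 7.27%, ash 6.64%, alder 29.7% and larch 51.4%, so larch is best, as forecast. Cedar stands 0.63 percentage points above ash, inside the margin of 1.5 points, and when cedar was heated at 30.0 min, past τ, its D stood at 0.0232% of the total charge. J does not stand after that: in ash, with D at 0.0245% at 20.0 min, J still climbs from 3.91% then to 6.64% at 40.0 min. A neighbour flask like larch, kept at 40 °C, holds that temperature beyond τ, and that temperature lies between those of ash and alder, so its J should lie between theirs. It ends with D at 0.0209% and J at 20.7%.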